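**Retrosynthetic overview**
- The C10–O bond is made last, by a late-stage allylic C–H benzoyloxylation of the 2-acetate/6-angelate (proposed new step).
- The C2 and C6 C–O bonds come from one double conjugate borylation–oxidation of a bicyclic cross-conjugated trienone; the isopropyl carbinol comes from organocerium addition to the C4 ketone.
- The seven-membered ring is closed by ring-closing metathesis (C8=C9) after an aldol condensation that attaches C6–C8 to the cyclopentenone.
- The five-membered ring comes from 3-ethoxycyclopent-2-enone; the C1 quaternary centre is set by asymmetric conjugate methylation.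
- Ring order: five-membered ring first (starting material), seven-membered ring second (metathesis).

Assumption: daucane numbering is used (C1 = methyl-bearing ring-fusion carbon, C2–C4 = other cyclopentane carbons with isopropyl on C4, C5 = ring-fusion CH, C6–C10 = seven-membered-ring carbons with methyl on C8; 11,12,13-trinor = no isopropyl group); β is the face of the C1 methyl, all bicyclic compounds have 1β-CH3, and the target is 2α-acetoxy-6α-angeloyloxy-10β-benzoyloxydauc-8-en-4β-ol (5α-H, angeloyl = (Z)-2-methylbut-2-enoyl).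

**Step 1**
Reactants: 1 3-ethoxycyclopent-2-en-1-one
Product: 3 3-allylcyclopent-2-en-1-one, via bromomagnesium tertiary alkoxide 2 (not isolated)
Conditions: CH2=CHCH2MgBr, Et2O, 0 °C; then 1 M HCl, 0 °C, 10 min
Reagents that add atoms: allylmagnesium bromide, C=CC[Mg]Br
Why: Stork–Danheiser sequence, in which 1,2-addition of the allyl Grignard reagent to the vinylogous ester and brief cold acid hydrolysis/dehydration give the transposed 3-substituted enone; no stereocentre is formed.

**Step 2**
Reactants: 3 3-allylcyclopent-2-en-1-one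
Product: 4 (R)-3-methyl-3-(prop-2-en-1-yl)cyclopentan-1-one
Conditions: Me3Al (1.5 equiv), Cu(O2CC4H3S) (5 mol %), biphenol-derived N,N-bis[1-(2-naphthyl)ethyl]phosphoramidite (10 mol %, enantiomer that gives the R ketone), Et2O, −30 °C; aq. NH4Cl
Reagents that add atoms: trimethylaluminium, C[Al](C)C
Why: Copper-catalysed asymmetric conjugate addition of Me3Al to a 3-substituted cyclopentenone (a known class for all-carbon quaternary centres), in which the chiral copper–phosphoramidite complex selects one enantioface and so sets the C1 quaternary stereocentre.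

**Step 3**
Reactants: 4 (R)-3-methyl-3-(prop-2-en-1-yl)cyclopentan-1-one
Product: 5 (R)-4-methyl-4-(prop-2-en-1-yl)cyclopent-2-en-1-one
Conditions: IBX (1.5 equiv), 4-methoxypyridine N-oxide (1.5 equiv), DMSO, 25 °C
Reagents that add atoms: none
Why: IBX-mediated α,β-dehydrogenation of a ketone, which can only occur on the C3–C2 side because the other α-carbon is next to the quaternary centre and has no β-hydrogen, so one enone forms and C1 is untouched.

**Step 4**
Reactants: 6 3-methylbut-3-en-1-ol
Product: 7 3-methylbut-3-enal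
Conditions: Dess–Martin periodinane, CH2Cl2, 0 → 25 °C; filtered solution used at once
Reagents that add atoms: none
Why: Dess–Martin oxidation of a primary alcohol under neutral non-aqueous conditions, which avoids isomerisation of the β,γ-unsaturated aldehyde to the conjugated isomer.

**Step 5**
Reactants: 5 (R)-4-methyl-4-(prop-2-en-1-yl)cyclopent-2-en-1-one; 7 3-methylbut-3-enal
Product: 11 (S,E)-4-methyl-5-(3-methylbut-3-en-1-ylidene)-4-(prop-2-en-1-yl)cyclopent-2-en-1-one, via lithium dienolate 8 (not isolated), via lithium aldolate 9 (not isolated), via aldol mesylate 10 (not isolated)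
Conditions: LiN(iPr)2, THF, −78 °C; 7, −78 °C; MsCl, −78 → 0 °C; DBU, 0 °C
Reagents that add atoms: none
Why: Aldol condensation (kinetic α'-enolate, aldol addition, E1cB elimination of the mesylate); only C5 can be enolised because the γ-position is quaternary, both aldol stereocentres are erased, and DBU gives the E-alkylidene with C7 cis to C1 as ring closure needs.

**Step 6**
Reactants: 11 (S,E)-4-methyl-5-(3-methylbut-3-en-1-ylidene)-4-(prop-2-en-1-yl)cyclopent-2-en-1-one
Product: 12 (1S)-11,12,13-trinordauca-2,5,8-trien-4-one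
Conditions: second-generation Grubbs catalyst RuCl2(=CHPh)(H2IMes)(PCy3) (5 mol %), 1,4-benzoquinone (10 mol %), CH2Cl2 (5 mM), 40 °C
Reagents that add atoms: none
Why: Ring-closing metathesis between the allyl alkene and the 1,1-disubstituted methallyl alkene closes the seven-membered ring and forms the trisubstituted C8=C9 alkene with loss of ethene; the conjugated enone alkenes do not react and benzoquinone suppresses isomerisation of the skipped diene.

**Step 7**
Reactants: 12 (1S)-11,12,13-trinordauca-2,5,8-trien-4-one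
Product: 14 2α,6α-dihydroxy-11,12,13-trinordauc-8-en-4-one, via bis(pinacolboronate) 13 (not isolated)
Conditions: B2pin2 (2.4 equiv), CuCl (10 mol %), DPEphos (10 mol %), NaOtBu (15 mol %), MeOH (4 equiv), THF, 0 → 25 °C; then NaBO3·4H2O, THF/H2O, 25 °C
Reagents that add atoms: sodium perborate, [Na+].[O-]OB=O
Why: Copper-catalysed conjugate borylation of both enone units followed by stereoretentive C–B oxidation; borylcupration and enolate protonation take place on the α-face anti to the C1 angular methyl, which sets C2 (O α), C6 (O α) and C5 (H α, trans ring fusion) at once, while the isolated C8=C9 alkene is inert.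

**Step 8**
Reactants: 14 2α,6α-dihydroxy-11,12,13-trinordauc-8-en-4-one
Product: 15 6α-angeloyloxy-2α-hydroxy-11,12,13-trinordauc-8-en-4-one
Conditions: (Z)-2-methylbut-2-enoic acid (1.1 equiv), 2,4,6-Cl3C6H2COCl, Et3N, toluene, 25 °C; then 14, 60 °C
Reagents that add atoms: angelic acid, C/C=C(/C)C(=O)O
Why: Yamaguchi-type mixed-anhydride esterification without DMAP keeps the Z geometry of the angeloyl group, and the bulky anhydride should acylate the equatorial C6 hydroxyl in preference to the neopentylic C2 hydroxyl next to the quaternary C1.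

**Step 9**
Reactants: 15 6α-angeloyloxy-2α-hydroxy-11,12,13-trinordauc-8-en-4-one
Product: 16 6α-angeloyloxydauc-8-ene-2α,4β-diol
Conditions: iPrMgCl/CeCl3 (2.5 equiv each, premixed), THF, −78 °C; aq. NH4Cl
Reagents that add atoms: isopropylmagnesium chloride, CC(C)[Mg]Cl
Why: 1,2-Addition of a weakly basic organocerium reagent (Imamoto conditions) to the enolisable ketone; the nucleophile enters C4 from the α-face, anti to the β-oriented C5–C6 bond and the C1 methyl, to give the 4β tertiary alcohol, the first equivalent being spent on the 2-OH while the hindered conjugated ester survives at −78 °C.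

**Step 10**
Reactants: 16 6α-angeloyloxydauc-8-ene-2α,4β-diol
Product: 17 2α-acetoxy-6α-angeloyloxydauc-8-en-4β-ol
Conditions: Ac2O, DMAP (cat.), pyridine, CH2Cl2, 0 → 25 °C
Reagents that add atoms: acetic anhydride, CC(=O)OC(C)=O
Why: DMAP-catalysed acetylation of the only secondary alcohol; the tertiary C4 alcohol does not react and no stereocentre changes.

**Step 11**
Reactants: 17 2α-acetoxy-6α-angeloyloxydauc-8-en-4β-ol
Product: 18 2α-acetoxy-6α-angeloyloxy-10β-benzoyloxydauc-8-en-4β-ol
Conditions: Pd(PPh3)4 (5 mol %), Xantphos (6 mol %), tBuOOC(O)Ph (1.5 equiv), PhCO2Cs (20 mol %), PhCF3, 450 nm LEDs, 25 °C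
Reagents that add atoms: tert-butyl peroxybenzoate, CC(C)(C)OOC(=O)c1ccccc1
Why: Proposed new method: photoexcited zerovalent palladium reduces the perester by single-electron transfer to a monovalent palladium benzoate and tBuO•, the electrophilic tBuO• abstracts the secondary allylic H-10 (C7–H is deactivated by the neighbouring acyloxy group, C14–H is primary), the allyl radical recombines with monovalent palladium on the α-face anti to the C1 methyl, and benzoate attacks the η3-allyl divalent palladium complex outer-sphere at the less substituted terminus C10 from the β-face, which keeps the C8=C9 alkene and sets 10β; reversible ionisation of allylic benzoates by zerovalent palladium should return any C8 or 10α isomer to the equatorial 10β-benzoate; the closest known reactions are the copper/perester Kharasch–Sosnovsky allylic benzoyloxylation and Tsuji–Trost substitution with carboxylates.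

**Compound list**
1 | 3-ethoxycyclopent-2-en-1-one | CCOC1=CC(=O)CC1 | starting material
2 | bromomagnesium 3-ethoxy-1-(prop-2-en-1-yl)cyclopent-2-en-1-olate | CCOC1=CC(CC=C)(O[Mg]Br)CC1 | intermediate
3 | 3-allylcyclopent-2-en-1-one | O=C1C=C(CC=C)CC1 | intermediate
4 | (R)-3-methyl-3-(prop-2-en-1-yl)cyclopentan-1-one | O=C1CC[C@](C)(CC=C)C1 | intermediate
5 | (R)-4-methyl-4-(prop-2-en-1-yl)cyclopent-2-en-1-one | O=C1C=C[C@](C)(CC=C)C1 | intermediate
6 | 3-methylbut-3-en-1-ol | CC(=C)CCO | starting material
7 | 3-methylbut-3-enal | CC(=C)CC=O | intermediate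
8 | lithium 3-methyl-3-(prop-2-en-1-yl)cyclopenta-1,4-dien-1-olate (α'-dienolate of 5, quaternary centre as in 5) | [Li]OC1=C[C@@](C)(CC=C)C=C1 | intermediate
9 | lithium aldolate of 5 and 7 (C5-(1-lithiooxy-3-methylbut-3-enyl) derivative of 5, diastereomer mixture at the two new centres) | O=C1C=C[C@](C)(CC=C)C1C(O[Li])CC(C)=C | intermediate
10 | methanesulfonate of the aldol from 5 and 7 (diastereomer mixture at the two new centres) | O=C1C=C[C@](C)(CC=C)C1C(OS(C)(=O)=O)CC(C)=C | intermediate
11 | (S,E)-4-methyl-5-(3-methylbut-3-en-1-ylidene)-4-(prop-2-en-1-yl)cyclopent-2-en-1-one | O=C1C=C[C@](C)(CC=C)/C1=C\CC(C)=C | intermediate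
12 | (1S)-11,12,13-trinordauca-2,5,8-trien-4-one, i.e. (S)-3a,6-dimethyl-4,7-dihydroazulen-1(3aH)-one | O=C1C=C[C@]2(C)CC=C(C)CC=C12 | intermediate
13 | 2α,6α-bis(4,4,5,5-tetramethyl-1,3,2-dioxaborolan-2-yl)-11,12,13-trinordauc-8-en-4-one (5α-H) | CC1(C)OB(OC1(C)C)[C@H]1CC(C)=CC[C@@]2(C)[C@@H](B3OC(C)(C)C(C)(C)O3)CC(=O)[C@H]12 | intermediate
14 | 2α,6α-dihydroxy-11,12,13-trinordauc-8-en-4-one (5α-H) | O[C@H]1CC(C)=CC[C@@]2(C)[C@@H](O)CC(=O)[C@H]12 | intermediate
15 | 6α-angeloyloxy-2α-hydroxy-11,12,13-trinordauc-8-en-4-one | C/C=C(/C)C(=O)O[C@H]1CC(C)=CC[C@@]2(C)[C@@H](O)CC(=O)[C@H]12 | intermediate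
16 | 6α-angeloyloxydauc-8-ene-2α,4β-diol | C/C=C(/C)C(=O)O[C@H]1CC(C)=CC[C@@]2(C)[C@@H](O)C[C@@](O)(C(C)C)[C@H]12 | intermediate
17 | 2α-acetoxy-6α-angeloyloxydauc-8-en-4β-ol | C/C=C(/C)C(=O)O[C@H]1CC(C)=CC[C@@]2(C)[C@@H](OC(C)=O)C[C@@](O)(C(C)C)[C@H]12 | intermediate
18 | 2α-acetoxy-6α-angeloyloxy-10β-benzoyloxydauc-8-en-4β-ol (CNP0248576.1) | C/C=C(/C)C(=O)O[C@H]1CC(C)=C[C@H](OC(=O)c2ccccc2)[C@@]2(C)[C@@H](OC(C)=O)C[C@@](O)(C(C)C)[C@H]12 | target

**Step count**
Total: 11 steps. Longest linear sequence: 10 steps (1, 2, 3, 5, 6, 7, 8, 9, 10, 11); step 4 is a one-step side branch.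

**Three steps most likely to fail**

Step 11 (the proposed new C–H benzoyloxylation) is the least certain. Hydrogen abstraction could occur at C7, C14 or the isopropyl methine, the benzoate could end up at C8 or as the 10α epimer, and the angelate could isomerise. The fallback uses known chemistry, sets out from 17 and returns at 18. Allylic C–H oxidation with Rh2(cap)4 (dirhodium tetracaprolactamate, 1 mol %), tBuOOH and K2CO3 in CH2Cl2 at 25 °C oxidises the methylene attached to the CH end of the trisubstituted alkene and gives 2α-acetoxy-6α-angeloyloxy-4β-hydroxydauc-8-en-10-one F1. Luche reduction (NaBH4, CeCl3·7H2O, MeOH, −78 °C) delivers hydride from the α-face anti to the C1 methyl and gives 2α-acetoxy-6α-angeloyloxydauc-8-ene-4β,10β-diol F2. BzCl, DMAP and pyridine then benzoylate the secondary allylic alcohol (the tertiary one is inert) to give 18.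

Step 8 (site-selective angeloylation of diol 14) may fail through poor C6/C2 selectivity, β-elimination of the β-acyloxy ketone, or Z to E isomerisation. The fallback sets out from 14 and returns at 17, and it moves the angeloylation to a stage without a ketone or a competing secondary alcohol. TBDPSCl and imidazole in DMF at 0 °C silylate only the less hindered C6 hydroxyl and give 6α-(tert-butyldiphenylsilyloxy)-2α-hydroxy-11,12,13-trinordauc-8-en-4-one F3. iPrMgCl/CeCl3 in THF at −78 °C gives 6α-(tert-butyldiphenylsilyloxy)dauc-8-ene-2α,4β-diol F4. Ac2O, DMAP and pyridine give 2α-acetoxy-6α-(tert-butyldiphenylsilyloxy)dauc-8-en-4β-ol F5. HF·pyridine in THF gives 2α-acetoxydauc-8-ene-4β,6α-diol F6. Esterification of F6 with the angelic 2,4,6-trichlorobenzoic mixed anhydride in toluene at 80 °C gives 17.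

Step 7 (double conjugate borylation) may fail through incomplete addition at the neopentylic C2, wrong-face addition at C6, or base-induced isomerisation of the skipped diene and epimerisation at C5. The fallback sets out from 12 and returns at 14. Weitz–Scheffer epoxidation of both enones (tBuOOH, DBU, CH2Cl2, 0 °C), with peroxide attack on C2 and C6 from the α-face, gives 2α,3α:5α,6α-diepoxy-11,12,13-trinordauc-8-en-4-one F7. SmI2 in THF/MeOH at −90 °C cleaves both Cα–O bonds reductively, and α-face protonation of the samarium enolate at C5 gives 14.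

**Further compounds**
F1 | step 11 | 2α-acetoxy-6α-angeloyloxy-4β-hydroxydauc-8-en-10-one | C/C=C(/C)C(=O)O[C@H]1CC(C)=CC(=O)[C@@]2(C)[C@@H](OC(C)=O)C[C@@](O)(C(C)C)[C@H]12
F2 | step 11 | 2α-acetoxy-6α-angeloyloxydauc-8-ene-4β,10β-diol | C/C=C(/C)C(=O)O[C@H]1CC(C)=C[C@H](O)[C@@]2(C)[C@@H](OC(C)=O)C[C@@](O)(C(C)C)[C@H]12
F3 | step 8 | 6α-(tert-butyldiphenylsilyloxy)-2α-hydroxy-11,12,13-trinordauc-8-en-4-one | CC(C)(C)[Si](O[C@H]1CC(C)=CC[C@@]2(C)[C@@H](O)CC(=O)[C@H]12)(c1ccccc1)c1ccccc1
F4 | step 8 | 6α-(tert-butyldiphenylsilyloxy)dauc-8-ene-2α,4β-diol | CC(C)(C)[Si](O[C@H]1CC(C)=CC[C@@]2(C)[C@@H](O)C[C@@](O)(C(C)C)[C@H]12)(c1ccccc1)c1ccccc1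
F5 | step 8 | 2α-acetoxy-6α-(tert-butyldiphenylsilyloxy)dauc-8-en-4β-ol | CC(C)(C)[Si](O[C@H]1CC(C)=CC[C@@]2(C)[C@@H](OC(C)=O)C[C@@](O)(C(C)C)[C@H]12)(c1ccccc1)c1ccccc1
F6 | step 8 | 2α-acetoxydauc-8-ene-4β,6α-diol | O[C@H]1CC(C)=CC[C@@]2(C)[C@@H](OC(C)=O)C[C@@](O)(C(C)C)[C@H]12
F7 | step 7 | 2α,3α:5α,6α-diepoxy-11,12,13-trinordauc-8-en-4-one | O=C1[C@@H]3O[C@@H]3[C@]2(C)CC=C(C)C[C@@H]4O[C@]124
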